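The naphthalene is numbered C1 (aryl), C2 (benzyl), C3 (OH), C4 (H), C4a and C8a for ring A, and C4a, C5 (OMe), C6 (OH), C7 (OMe), C8 and C8a for ring B. With C1 and C2 drawn as sp3 carbons, the C3(O)=C4 bond becomes an enol ether alkene on ring-B carbon C4a. That alkene is the metathesis product of a C4a styrene and a 2-silyloxy-1-alkene, and this makes the key step possible.
Retrosynthetic cuts, in order: the four O-protecting groups, the C1=C2 unsaturation, C3=C4 (ring-closing metathesis), C1–aryl (conjugate addition), the enone C1=C2 (Horner–Wadsworth–Emmons), C2–CH2Ar (phosphonate alkylation), C4a–vinyl (Stille coupling).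
Forward: ring B comes from syringaldehyde and receives bromine, then vinyl, at C4a. The C2–C3 unit arrives with its benzyl group as a β-ketophosphonate, and the C1 aryl group arrives as a cuprate. Ring A is the only ring formed (step 10) and is aromatized in step 11.
Stereochemistry: the target has no stereocentre. C1 and C2 are transient sp3 centres, made without control as a racemic diastereomer mixture and erased by the dehydrogenation.

Key step: step 10

Assumption: the target SMILES carries no stereodescriptor, so the hindered C1–aryl axis is treated as stereochemically undefined and no control over it is sought.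

Step 1
Reactants: 1 syringaldehyde (4-hydroxy-3,5-dimethoxybenzaldehyde)
Product: 2 4-(benzyloxy)-3,5-dimethoxybenzaldehyde
Conditions: BnBr, K2CO3, DMF, rt
Reagents that add atoms: benzyl bromide, BrCc1ccccc1
Why: Williamson etherification of the acidic para-formyl phenol masks the future C6 oxygen as a hydrogenolysable ether that is inert to the later bases, organometallics and ruthenium carbene.

Step 2
Reactants: 2 4-(benzyloxy)-3,5-dimethoxybenzaldehyde
Product: 3 4-(benzyloxy)-2-bromo-3,5-dimethoxybenzaldehyde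
Conditions: NBS, MeCN, rt, dark
Reagents that add atoms: N-bromosuccinimide, O=C1CCC(=O)N1Br
Why: In this electrophilic aromatic bromination the two free ring positions are equivalent, each ortho to one methoxy group and para to the other, so a single monobromide should form while the unactivated phenyl ring of the benzyl ether stays untouched.

Step 3
Reactants: 3 4-(benzyloxy)-2-bromo-3,5-dimethoxybenzaldehyde
Product: 4 4-(benzyloxy)-2-ethenyl-3,5-dimethoxybenzaldehyde
Conditions: tributyl(vinyl)stannane, Pd(PPh3)4 (5 mol %), toluene, 100 °C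
Reagents that add atoms: tributyl(vinyl)stannane, C=C[Sn](CCCC)(CCCC)CCCC
Why: In this Stille coupling the ortho formyl group assists oxidative addition of zerovalent palladium into the C–Br bond, and the neutral medium spares the aldehyde while the future C4 carbon is installed.

Step 4
Reactants: 5 [4-(benzyloxy)-3-methoxyphenyl]methanol
Product: 6 1-(benzyloxy)-4-(bromomethyl)-2-methoxybenzene
Conditions: PBr3, Et2O, 0 °C; used without storage
Reagents that add atoms: phosphorus tribromide, BrP(Br)Br
Why: Bromide displaces the phosphite ester of a primary, electron-rich benzylic alcohol quickly at low temperature, and the aryl benzyl ether is not affected.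

Step 5
Reactants: 7 diethyl (2-oxopropyl)phosphonate; 6 1-(benzyloxy)-4-(bromomethyl)-2-methoxybenzene
Product: 9 diethyl {1-[4-(benzyloxy)-3-methoxyphenyl]-3-oxobutan-2-yl}phosphonate (racemic), via sodium phosphonoenolate 8 (not isolated)
Conditions: NaH, THF, 0 °C; then 6, 0 °C → 45 °C
Reagents that add atoms: sodium hydride, [Na+].[H-] (sodium of 8 only)
Why: SN2 C-alkylation of the stabilized β-ketophosphonate anion with a reactive benzylic bromide places the benzyl group on the future C2 without regiochemical ambiguity.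

Step 6
Reactants: 4 4-(benzyloxy)-2-ethenyl-3,5-dimethoxybenzaldehyde; 9 diethyl {1-[4-(benzyloxy)-3-methoxyphenyl]-3-oxobutan-2-yl}phosphonate
Product: 10 (E)-3-[4-(benzyloxy)-3-methoxybenzyl]-4-[4-(benzyloxy)-2-ethenyl-3,5-dimethoxyphenyl]but-3-en-2-one (geometry of no consequence)
Conditions: activated Ba(OH)2, THF/H2O, rt → 45 °C
Reagents that add atoms: none
Why: The Horner–Wadsworth–Emmons olefination forms the double bond at the phosphonate carbon, which avoids the regiochemical problem of an aldol on an unsymmetrical ketone; the mild heterogeneous base spares the styrene and should keep γ-deprotonation, which would move the double bond to the other benzylic carbon, to a minimum.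

Step 7
Reactants: 11 4-bromo-3-methoxyphenol
Product: 12 4-(benzyloxy)-1-bromo-2-methoxybenzene
Conditions: BnBr, K2CO3, acetone, reflux
Reagents that add atoms: benzyl bromide, BrCc1ccccc1
Why: Williamson etherification removes the acidic proton before metalation and gives this phenol the same protecting group as the other two.

Step 8
Reactants: 12 4-(benzyloxy)-1-bromo-2-methoxybenzene; 10 (E)-3-[4-(benzyloxy)-3-methoxybenzyl]-4-[4-(benzyloxy)-2-ethenyl-3,5-dimethoxyphenyl]but-3-en-2-one
Product: 16 4-[4-(benzyloxy)-2-methoxyphenyl]-4-[4-(benzyloxy)-2-ethenyl-3,5-dimethoxyphenyl]-3-[4-(benzyloxy)-3-methoxybenzyl]butan-2-one (racemic diastereomer mixture), via aryllithium 13 (not isolated), via lithium diarylcuprate 14 (not isolated), via trimethylsilyl enol ether 15 (not isolated)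
Conditions: 12, n-BuLi, THF, −78 °C; CuI, −78 → −40 °C; TMSCl, then 10, −78 → −20 °C; then 1 M HCl, THF, 0 °C
Reagents that add atoms: n-butyllithium, [Li]CCCC (lithium of 13); copper iodide CuI, [Cu]I (copper of 14); chlorotrimethylsilane, C[Si](C)(C)Cl (silyl group of 15)
Why: Bromine–lithium exchange, transmetalation to copper and silyl-chloride-accelerated 1,4-addition of the soft diarylcuprate form the C1–aryl bond without touching the styrene or the ethers; C1 and C2 arise without control, which is harmless because step 11 erases both.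

Step 9
Reactants: 16 4-[4-(benzyloxy)-2-methoxyphenyl]-4-[4-(benzyloxy)-2-ethenyl-3,5-dimethoxyphenyl]-3-[4-(benzyloxy)-3-methoxybenzyl]butan-2-one
Product: 18 tert-butyl({4-[4-(benzyloxy)-2-methoxyphenyl]-4-[4-(benzyloxy)-2-ethenyl-3,5-dimethoxyphenyl]-3-[4-(benzyloxy)-3-methoxybenzyl]but-1-en-2-yl}oxy)dimethylsilane (racemic diastereomer mixture), via lithium enolate 17 (not isolated)
Conditions: LDA (commercial solution), THF, −78 °C; TBSCl, DMPU, −78 → 0 °C; Et3N-deactivated silica
Reagents that add atoms: lithium diisopropylamide, [Li+].CC(C)[N-]C(C)C (lithium of 17); tert-butyldimethylsilyl chloride, CC(C)(C)[Si](C)(C)Cl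
Why: Kinetic enolization followed by O-silylation should be selective for the methyl group, because the only other α-hydrogen (C2–H) is buried between the benzyl and diarylmethyl groups.

Step 10
Reactants: 18 tert-butyl({4-[4-(benzyloxy)-2-methoxyphenyl]-4-[4-(benzyloxy)-2-ethenyl-3,5-dimethoxyphenyl]-3-[4-(benzyloxy)-3-methoxybenzyl]but-1-en-2-yl}oxy)dimethylsilane
Product: 19 6-(benzyloxy)-1-[4-(benzyloxy)-2-methoxyphenyl]-2-[4-(benzyloxy)-3-methoxybenzyl]-3-(tert-butyldimethylsilyloxy)-5,7-dimethoxy-1,2-dihydronaphthalene (racemic diastereomer mixture)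
Conditions: second-generation Grubbs catalyst (H2IMes)(PCy3)Cl2Ru=CHPh (5–10 mol %), degassed toluene (0.005 M), 80 °C, slow argon sparge
Reagents that add atoms: none
Why: After phosphine loss the ruthenium benzylidene exchanges with the monosubstituted C4a styrene, the resulting aryl alkylidene adds to the tethered 2-silyloxyalkene in a [2+2] step that puts ruthenium on the CH2 terminus, and cycloreversion delivers the C3=C4 bond and Ru=CH2, which re-enters the cycle with loss of ethene. The closest known chemistry is ring-closing metathesis of acyclic silyl enol ethers with second-generation ruthenium carbenes to give cyclic silyl enol ethers, together with metathesis-then-aromatization routes to naphthols. Ring A closes as a six-membered carbocycle from a 1,7-diene, and two tether atoms are the ortho carbons C4a and C8a of ring B, which hold both alkenes on the same side. No stereocentre is created, and C1 and C2 are carried through as a mixture whose members converge in step 11. The selectivity needed is initiation at the styrene rather than the enol ether; the geminally disubstituted, silyloxy-bearing alkene is too hindered to load the catalyst or to dimerize, while high dilution and ethene removal disfavour stilbene-type dimerization of the styrene. The neutral aprotic medium leaves the silyl enol ether, the benzyl ethers and the methyl ethers intact.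

Step 11
Reactants: 19 6-(benzyloxy)-1-[4-(benzyloxy)-2-methoxyphenyl]-2-[4-(benzyloxy)-3-methoxybenzyl]-3-(tert-butyldimethylsilyloxy)-5,7-dimethoxy-1,2-dihydronaphthalene
Product: 20 6-(benzyloxy)-1-[4-(benzyloxy)-2-methoxyphenyl]-2-[4-(benzyloxy)-3-methoxybenzyl]-3-(tert-butyldimethylsilyloxy)-5,7-dimethoxynaphthalene
Conditions: DDQ (1.05 equiv), 2,4,6-collidine, toluene, 0 °C → rt
Reagents that add atoms: none
Why: In this quinone dehydrogenation DDQ abstracts hydride from the doubly benzylic C1–H, whose cation is stabilized by ortho and para oxygen substituents on both rings, and loss of the C2 proton aromatizes ring A with oxygen already on C3; one equivalent of oxidant and the collidine buffer protect the benzyl ethers and the silyl group.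

Step 12
Reactants: 20 6-(benzyloxy)-1-[4-(benzyloxy)-2-methoxyphenyl]-2-[4-(benzyloxy)-3-methoxybenzyl]-3-(tert-butyldimethylsilyloxy)-5,7-dimethoxynaphthalene
Product: 21 7-(benzyloxy)-4-[4-(benzyloxy)-2-methoxyphenyl]-3-[4-(benzyloxy)-3-methoxybenzyl]-6,8-dimethoxynaphthalen-2-ol
Conditions: TBAF, AcOH, THF, 0 °C
Reagents that add atoms: none
Why: Fluoride-induced desilylation of an aryl silyl ether is driven by the strong Si–F bond, and acetic acid protonates the electron-rich naphthoxide before air can oxidize it.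

Step 13
Reactants: 21 7-(benzyloxy)-4-[4-(benzyloxy)-2-methoxyphenyl]-3-[4-(benzyloxy)-3-methoxybenzyl]-6,8-dimethoxynaphthalen-2-ol
Product: 22 4-(4-hydroxy-2-methoxyphenyl)-3-(4-hydroxy-3-methoxybenzyl)-6,8-dimethoxynaphthalene-2,7-diol (CNP0000246.0)
Conditions: H2 (1 atm), 10% Pd/C, EtOAc/MeOH, rt; work-up under argon
Reagents that add atoms: none
Why: Catalytic hydrogenolysis cleaves the three aryl benzyl ethers in one operation, and the naphthalene core, the methyl ethers and the diarylmethane C–C bonds are inert at atmospheric pressure.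

Compound list
1 | syringaldehyde | COc1cc(C=O)cc(OC)c1O | starting material
2 | 4-(benzyloxy)-3,5-dimethoxybenzaldehyde | COc1cc(C=O)cc(OC)c1OCc1ccccc1 | intermediate
3 | 4-(benzyloxy)-2-bromo-3,5-dimethoxybenzaldehyde | COc1cc(C=O)c(Br)c(OC)c1OCc1ccccc1 | intermediate
4 | 4-(benzyloxy)-2-ethenyl-3,5-dimethoxybenzaldehyde | COc1cc(C=O)c(C=C)c(OC)c1OCc1ccccc1 | intermediate
5 | [4-(benzyloxy)-3-methoxyphenyl]methanol | COc1cc(CO)ccc1OCc1ccccc1 | starting material
6 | 1-(benzyloxy)-4-(bromomethyl)-2-methoxybenzene | COc1cc(CBr)ccc1OCc1ccccc1 | intermediate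
7 | diethyl (2-oxopropyl)phosphonate | CCOP(=O)(CC(C)=O)OCC | starting material
8 | sodium enolate of diethyl (2-oxopropyl)phosphonate | [Na+].CCOP(=O)(OCC)C=C(C)[O-] | intermediate
9 | diethyl {1-[4-(benzyloxy)-3-methoxyphenyl]-3-oxobutan-2-yl}phosphonate (racemic) | CCOP(=O)(OCC)C(Cc1ccc(OCc2ccccc2)c(OC)c1)C(C)=O | intermediate
10 | (E)-3-[4-(benzyloxy)-3-methoxybenzyl]-4-[4-(benzyloxy)-2-ethenyl-3,5-dimethoxyphenyl]but-3-en-2-one | CC(=O)/C(Cc1ccc(OCc2ccccc2)c(OC)c1)=C/c1cc(OC)c(OCc2ccccc2)c(OC)c1C=C | intermediate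
11 | 4-bromo-3-methoxyphenol | COc1cc(O)ccc1Br | starting material
12 | 4-(benzyloxy)-1-bromo-2-methoxybenzene | COc1cc(OCc2ccccc2)ccc1Br | intermediate
13 | [4-(benzyloxy)-2-methoxyphenyl]lithium | [Li]c1ccc(OCc2ccccc2)cc1OC | intermediate
14 | lithium bis[4-(benzyloxy)-2-methoxyphenyl]cuprate | [Li+].COc1cc(OCc2ccccc2)ccc1[Cu-]c1ccc(OCc2ccccc2)cc1OC | intermediate
15 | 4-[4-(benzyloxy)-2-methoxyphenyl]-4-[4-(benzyloxy)-2-ethenyl-3,5-dimethoxyphenyl]-3-[4-(benzyloxy)-3-methoxybenzyl]-2-(trimethylsilyloxy)but-2-ene (racemic, alkene isomers) | CC(O[Si](C)(C)C)=C(Cc1ccc(OCc2ccccc2)c(OC)c1)C(c1ccc(OCc2ccccc2)cc1OC)c1cc(OC)c(OCc2ccccc2)c(OC)c1C=C | intermediate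
16 | 4-[4-(benzyloxy)-2-methoxyphenyl]-4-[4-(benzyloxy)-2-ethenyl-3,5-dimethoxyphenyl]-3-[4-(benzyloxy)-3-methoxybenzyl]butan-2-one (racemic diastereomer mixture) | CC(=O)C(Cc1ccc(OCc2ccccc2)c(OC)c1)C(c1ccc(OCc2ccccc2)cc1OC)c1cc(OC)c(OCc2ccccc2)c(OC)c1C=C | intermediate
17 | lithium but-1-en-2-olate (methyl-side enolate) of 16 | [Li]OC(=C)C(Cc1ccc(OCc2ccccc2)c(OC)c1)C(c1ccc(OCc2ccccc2)cc1OC)c1cc(OC)c(OCc2ccccc2)c(OC)c1C=C | intermediate
18 | tert-butyldimethylsilyl but-1-en-2-yl enol ether of 16 (racemic diastereomer mixture) | C=Cc1c(OC)c(OCc2ccccc2)c(OC)cc1C(c1ccc(OCc2ccccc2)cc1OC)C(Cc1ccc(OCc2ccccc2)c(OC)c1)C(=C)O[Si](C)(C)C(C)(C)C | intermediate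
19 | 6-(benzyloxy)-1-[4-(benzyloxy)-2-methoxyphenyl]-2-[4-(benzyloxy)-3-methoxybenzyl]-3-(tert-butyldimethylsilyloxy)-5,7-dimethoxy-1,2-dihydronaphthalene (racemic diastereomer mixture) | CC(C)(C)[Si](C)(C)OC1=Cc2c(OC)c(OCc3ccccc3)c(OC)cc2C(c2ccc(OCc3ccccc3)cc2OC)C1Cc1ccc(OCc2ccccc2)c(OC)c1 | intermediate
20 | 6-(benzyloxy)-1-[4-(benzyloxy)-2-methoxyphenyl]-2-[4-(benzyloxy)-3-methoxybenzyl]-3-(tert-butyldimethylsilyloxy)-5,7-dimethoxynaphthalene | CC(C)(C)[Si](C)(C)Oc1cc2c(OC)c(OCc3ccccc3)c(OC)cc2c(-c2ccc(OCc3ccccc3)cc2OC)c1Cc1ccc(OCc2ccccc2)c(OC)c1 | intermediate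
21 | 7-(benzyloxy)-4-[4-(benzyloxy)-2-methoxyphenyl]-3-[4-(benzyloxy)-3-methoxybenzyl]-6,8-dimethoxynaphthalen-2-ol | Oc1cc2c(OC)c(OCc3ccccc3)c(OC)cc2c(-c2ccc(OCc3ccccc3)cc2OC)c1Cc1ccc(OCc2ccccc2)c(OC)c1 | intermediate
22 | 4-(4-hydroxy-2-methoxyphenyl)-3-(4-hydroxy-3-methoxybenzyl)-6,8-dimethoxynaphthalene-2,7-diol | COc1cc(Cc2c(O)cc3c(OC)c(O)c(OC)cc3c2-c2ccc(O)cc2OC)ccc1O | target

Total step count: 13
Longest linear sequence: 10 steps (1, 2, 3, 6, 8, 9, 10, 11, 12, 13)

Steps most likely to fail

Step 8, conjugate addition.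
- **Risk:** The β-carbon is screened by the α-benzyl group and by the ortho-vinyl ring, and the nucleophile carries an ortho-methoxy group. The 1,4-addition may therefore become slower than thermal decay of the cuprate, attack at the carbonyl group or electron-transfer reduction of the enone.
- **Fallback:** It sets out from 4 and returns at 16. The order of bond formation is changed so that copper meets an unhindered enone and the benzyl group is attached last. Claisen–Schmidt condensation of 4 with excess acetone (aq. NaOH, rt) should give (E)-4-[4-(benzyloxy)-2-ethenyl-3,5-dimethoxyphenyl]but-3-en-2-one F1. Cuprate 14 with TMSCl should add to this disubstituted enone and, after a non-acidic work-up, leave the regiodefined internal enol ether 4-[4-(benzyloxy)-2-methoxyphenyl]-4-[4-(benzyloxy)-2-ethenyl-3,5-dimethoxyphenyl]-2-(trimethylsilyloxy)but-2-ene F2. ZnBr2-catalysed SN1-type alkylation of this silyl enol ether with the readily ionized bromide 6 (CH2Cl2, −20 °C → rt) should then form the C2–CH2Ar bond and give 16.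

Step 10, ring-closing metathesis.
- **Risk:** Loading on a styrene flanked by two ortho substituents, and ruthenacyclobutane formation with the hindered enol ether, may be slow enough for catalyst decay, alkene isomerization or intermolecular dimerization of the styrene to compete.
- **Fallback:** It sets out from 3 and returns at 19. Ring A is closed at C4–C4a instead, so no vinyl group is needed.
  - Horner–Wadsworth–Emmons reaction of 3 with 9 under the conditions of step 6 should give (E)-4-[4-(benzyloxy)-2-bromo-3,5-dimethoxyphenyl]-3-[4-(benzyloxy)-3-methoxybenzyl]but-3-en-2-one F3.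
  - Cuprate 14 with TMSCl at −78 °C, where the hindered, electron-rich bromide should exchange only slowly, should give the trimethylsilyl enol ether of the adduct F4. Dilute acid should hydrolyse it to 4-[4-(benzyloxy)-2-bromo-3,5-dimethoxyphenyl]-4-[4-(benzyloxy)-2-methoxyphenyl]-3-[4-(benzyloxy)-3-methoxybenzyl]butan-2-one F5.
  - Intramolecular palladium-catalysed ketone α-arylation (Pd2(dba)3, XPhos, NaOtBu, toluene, 80 °C) can engage only the methyl-side enolate, because the other side would need a four-membered ring. It should give 7-(benzyloxy)-4-[4-(benzyloxy)-2-methoxyphenyl]-3-[4-(benzyloxy)-3-methoxybenzyl]-6,8-dimethoxy-3,4-dihydronaphthalen-2(1H)-one F6.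
  - TBSOTf and Et3N in CH2Cl2 should enolize this 2-tetralone toward the benzylic C4 and deliver 19.

Step 11, dehydrogenation.
- **Risk:** Over-oxidation at the electron-rich diarylmethane CH2, oxidative loss of benzyl ethers, or adduct formation between the quinone and the enol ether may erode the material.
- **Fallback:** It sets out from 19 and returns at 21. The oxidant is replaced by a halogenation–elimination sequence. NBS in THF at −78 °C should brominate the silyl enol ether much faster than any arene and give 7-(benzyloxy)-4-[4-(benzyloxy)-2-methoxyphenyl]-3-[4-(benzyloxy)-3-methoxybenzyl]-1-bromo-6,8-dimethoxy-3,4-dihydronaphthalen-2(1H)-one F7. DBU in THF should then enolize it toward C2 and expel bromide in a vinylogous elimination, and tautomerization gives the free naphthol 21, so step 12 is skipped as well.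

Further compounds
F1 | step 8 | (E)-4-[4-(benzyloxy)-2-ethenyl-3,5-dimethoxyphenyl]but-3-en-2-one | CC(=O)/C=C/c1cc(OC)c(OCc2ccccc2)c(OC)c1C=C
F2 | step 8 | 4-[4-(benzyloxy)-2-methoxyphenyl]-4-[4-(benzyloxy)-2-ethenyl-3,5-dimethoxyphenyl]-2-(trimethylsilyloxy)but-2-ene (racemic, alkene isomers) | CC(O[Si](C)(C)C)=CC(c1ccc(OCc2ccccc2)cc1OC)c1cc(OC)c(OCc2ccccc2)c(OC)c1C=C
F3 | step 10 | (E)-4-[4-(benzyloxy)-2-bromo-3,5-dimethoxyphenyl]-3-[4-(benzyloxy)-3-methoxybenzyl]but-3-en-2-one | CC(=O)/C(Cc1ccc(OCc2ccccc2)c(OC)c1)=C/c1cc(OC)c(OCc2ccccc2)c(OC)c1Br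
F4 | step 10 | 4-[4-(benzyloxy)-2-bromo-3,5-dimethoxyphenyl]-4-[4-(benzyloxy)-2-methoxyphenyl]-3-[4-(benzyloxy)-3-methoxybenzyl]-2-(trimethylsilyloxy)but-2-ene (racemic, alkene isomers) | CC(O[Si](C)(C)C)=C(Cc1ccc(OCc2ccccc2)c(OC)c1)C(c1ccc(OCc2ccccc2)cc1OC)c1cc(OC)c(OCc2ccccc2)c(OC)c1Br
F5 | step 10 | 4-[4-(benzyloxy)-2-bromo-3,5-dimethoxyphenyl]-4-[4-(benzyloxy)-2-methoxyphenyl]-3-[4-(benzyloxy)-3-methoxybenzyl]butan-2-one (racemic diastereomer mixture) | CC(=O)C(Cc1ccc(OCc2ccccc2)c(OC)c1)C(c1ccc(OCc2ccccc2)cc1OC)c1cc(OC)c(OCc2ccccc2)c(OC)c1Br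
F6 | step 10 | 7-(benzyloxy)-4-[4-(benzyloxy)-2-methoxyphenyl]-3-[4-(benzyloxy)-3-methoxybenzyl]-6,8-dimethoxy-3,4-dihydronaphthalen-2(1H)-one (racemic diastereomer mixture) | O=C1Cc2c(OC)c(OCc3ccccc3)c(OC)cc2C(c2ccc(OCc3ccccc3)cc2OC)C1Cc1ccc(OCc2ccccc2)c(OC)c1
F7 | step 11 | 7-(benzyloxy)-4-[4-(benzyloxy)-2-methoxyphenyl]-3-[4-(benzyloxy)-3-methoxybenzyl]-1-bromo-6,8-dimethoxy-3,4-dihydronaphthalen-2(1H)-one (racemic diastereomer mixture) | O=C1C(Br)c2c(OC)c(OCc3ccccc3)c(OC)cc2C(c2ccc(OCc3ccccc3)cc2OC)C1Cc1ccc(OCc2ccccc2)c(OC)c1
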